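**Retrosynthetic overview**
- Callophycoic acid F ⇐ the 6-bromo acid (Br/Mg exchange, protonation) ⇐ its methyl ester; bromine at C6 is a temporary regiocontrol element.
- The oxepine ring ⇐ a 2-(homofarnesyl)-2-vinyloxirane plus a 3-bromo-4-(methoxycarbonyl)benzyne in a formal (5+2) ring expansion: O1–C9a forms first, then C5–C5a closes the seven-membered ring.
- Enabling feature: between the adjacent benzene carbons C9a and C5a the oxepine ring carries O1–C2H2–C3(R)=C4H–C5H2, which is a vinyloxirane (O1, C2, C3 as the three-membered ring, C4=C5 as the vinyl group) opened in the SN2′ sense, so C9a/C5a can be an aryne.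
- Vinyloxirane ⇐ chlorohydrin ⇐ chloromethyl ketone ⇐ Weinreb amide ⇐ (2E,6E)-farnesyl bromide + acetamide enolate; aryne ⇐ aryl(mesityl)iodonium triflate ⇐ methyl 2-bromo-4-iodobenzoate.
- Ring order: benzene ring bought; oxirane (step 4); oxepine (step 6).

Key step: step 6

Assumption: commercial (2E,6E)-farnesyl bromide is taken as the pure E,E isomer; the chlorohydrin and the oxirane are racemic, which is without consequence because that carbon becomes sp2 in step 6 and the target has no stereocentre.

Step 1
Reactants: 1 (2E,6E)-farnesyl bromide; 2 N-methoxy-N-methylacetamide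
Product: 4 (4E,8E)-N-methoxy-N,5,9,13-tetramethyltetradeca-4,8,12-trienamide, via lithium amide enolate 3 (not isolated)
Conditions: LiN(iPr)2, THF, −78 °C; then 1, −78 to −20 °C
Reagents that add atoms: none
Why: SN2 C-alkylation of an amide lithium enolate by a primary allylic bromide (enolate alkylation), which leaves the E olefins of the farnesyl unit untouched.

Step 2
Reactants: 4 (4E,8E)-N-methoxy-N,5,9,13-tetramethyltetradeca-4,8,12-trienamide
Product: 6 (5E,9E)-1-chloro-6,10,14-trimethylpentadeca-5,9,13-trien-2-one, via lithium hemiaminal chelate 5 (not isolated)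
Conditions: ClCH2I, MeLi·LiBr, THF, −78 °C; then aq NH4Cl
Reagents that add atoms: chloroiodomethane, ClCI
Why: Weinreb ketone synthesis with chloromethyllithium generated by I/Li exchange in the presence of the amide, where the chelated tetrahedral adduct 5 should stop the reaction at mono-addition and collapse to the chloromethyl ketone on quench.

Step 3
Reactants: 6 (5E,9E)-1-chloro-6,10,14-trimethylpentadeca-5,9,13-trien-2-one
Product: 7 (6E,10E)-3-(chloromethyl)-7,11,15-trimethylhexadeca-1,6,10,14-tetraen-3-ol (racemic)
Conditions: CH2=CHMgBr, THF, −78 °C; then aq NH4Cl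
Reagents that add atoms: vinylmagnesium bromide, C=C[Mg]Br
Why: Grignard 1,2-addition to the ketone should outrun enolisation and chloride displacement at −78 °C; the new carbinol centre forms racemic and is erased in step 6.

Step 4
Reactants: 7 (6E,10E)-3-(chloromethyl)-7,11,15-trimethylhexadeca-1,6,10,14-tetraen-3-ol
Product: 8 2-ethenyl-2-[(3E,7E)-4,8,12-trimethyltrideca-3,7,11-trien-1-yl]oxirane (racemic)
Conditions: K2CO3, MeOH, rt
Reagents that add atoms: none
Why: intramolecular Williamson reaction (3-exo-tet closure of the chlorohydrin alkoxide), the standard route to 2-alkyl-2-vinyloxiranes.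

Step 5
Reactants: 9 methyl 2-bromo-4-iodobenzoate
Product: 10 [3-bromo-4-(methoxycarbonyl)phenyl](2,4,6-trimethylphenyl)iodonium trifluoromethanesulfonate
Conditions: mCPBA, TfOH, mesitylene, CH2Cl2, 0 °C to rt
Reagents that add atoms: mesitylene, Cc1cc(C)cc(C)c1; trifluoromethanesulfonic acid, OS(=O)(=O)C(F)(F)F
Why: one-pot oxidation of the aryl iodide to trivalent iodine and electrophilic arylation of mesitylene (diaryliodonium salt synthesis), favoured by the electron-poor iodoarene/electron-rich arene pairing and leaving ester and aryl bromide untouched.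

Step 6
Reactants: 8 2-ethenyl-2-[(3E,7E)-4,8,12-trimethyltrideca-3,7,11-trien-1-yl]oxirane; 10 [3-bromo-4-(methoxycarbonyl)phenyl](2,4,6-trimethylphenyl)iodonium trifluoromethanesulfonate
Product: 13 methyl 6-bromo-3-[(3E,7E)-4,8,12-trimethyltrideca-3,7,11-trien-1-yl]-2,5-dihydro-1-benzoxepine-7-carboxylate, via bromo ester aryne 11 (not isolated), via aryl oxiranium zwitterion 12 (not isolated)
Conditions: K3PO4 (anhydrous, powdered), MeCN/CH2Cl2, rt; 10 added in portions to 8 (1.3 equiv)
Reagents that add atoms: none
Why: Proposed new method: K3PO4 removes the proton of 10 that lies between bromine and the iodonium group and iodomesitylene departs (known aryne generation from aryl(mesityl)iodonium salts) to give aryne 11; the oxirane oxygen of 8 adds to the aryne carbon remote from bromine to give the 2-bromoaryl anion/oxiranium zwitterion 12, whose carbanion attacks the terminal vinyl carbon in a charge-accelerated [3,3] (SN2′) shift through a six-membered transition state while the tertiary allylic C–O bond breaks, which forms the aryl–CH2 bond and releases the oxirane strain. The closest known reaction types are the insertion of arynes into a C–O bond of epoxides and the aryne-triggered aza-Claisen ring expansion of 2-vinyl azacycles to benzo-fused medium rings. The oxepine ring closes by expansion of the oxirane from three to seven members (formal (5+2) annulation; seen from the new ring, a 7-endo-trig attack on the vinyl group), and the retained O1–C2 bond forces the new trisubstituted C3=C4 olefin into the only geometry a seven-membered ring allows. No stereocentre is created, and the racemic quaternary carbon of 8 becomes sp2. The step needs the oxygen to end up para and the carbon meta to the ester, which the bromine next to the aryne should secure by distorting the triple bond so that the distal carbon is the electrophilic one, with the ester acting in the same sense. It also needs the [3,3] collapse to beat 1,2-collapse to a dihydrobenzofuran and aryne ene reactions at the chain olefins, for which the allowed six-membered transition state, the weak allylic C–O bond, the excess of 8 and the slow heterogeneous release of the aryne are relied on.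

Step 7
Reactants: 13 methyl 6-bromo-3-[(3E,7E)-4,8,12-trimethyltrideca-3,7,11-trien-1-yl]-2,5-dihydro-1-benzoxepine-7-carboxylate
Product: 14 6-bromo-3-[(3E,7E)-4,8,12-trimethyltrideca-3,7,11-trien-1-yl]-2,5-dihydro-1-benzoxepine-7-carboxylic acid
Conditions: LiOH, THF/MeOH/H2O, 40 °C; then cold dilute aq HCl to pH 3
Reagents that add atoms: none
Why: ester saponification, to which the aryl bromide, the allyl aryl ether and the olefins are inert; the acidification is kept cold and brief to spare the trisubstituted olefins.

Step 8
Reactants: 14 6-bromo-3-[(3E,7E)-4,8,12-trimethyltrideca-3,7,11-trien-1-yl]-2,5-dihydro-1-benzoxepine-7-carboxylic acid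
Product: 17 callophycoic acid F (3-[(3E,7E)-4,8,12-trimethyltrideca-3,7,11-trien-1-yl]-2,5-dihydro-1-benzoxepine-7-carboxylic acid), via chloromagnesium carboxylate 15 (not isolated), via ring-magnesiated carboxylate 16 (not isolated)
Conditions: MeMgCl, LiCl, THF, −20 °C; then iPrMgCl·LiCl, −20 °C to rt; then cold dilute aq HCl
Reagents that add atoms: none
Why: halogen–magnesium exchange on an unprotected carboxylic acid, in which MeMgCl masks the acid as carboxylate 15, the ortho C–Br bond exchanges with iPrMgCl·LiCl under chelation assistance to give 16, and protonation installs hydrogen at C6, while the carboxylate resists Grignard addition and the olefins, the allyl aryl ether and the C5 methylene are not attacked.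

**Compound list**
1 | (2E,6E)-farnesyl bromide ((2E,6E)-1-bromo-3,7,11-trimethyldodeca-2,6,10-triene) | CC(C)=CCC/C(C)=C/CC/C(C)=C/CBr | starting material
2 | N-methoxy-N-methylacetamide | CC(=O)N(C)OC | starting material
3 | lithium enolate of N-methoxy-N-methylacetamide (not isolated) | C=C(O[Li])N(C)OC | intermediate
4 | (4E,8E)-N-methoxy-N,5,9,13-tetramethyltetradeca-4,8,12-trienamide | CC(C)=CCC/C(C)=C/CC/C(C)=C/CCC(=O)N(C)OC | intermediate
5 | lithium alkoxide of the chloromethyl adduct of 4 (tetrahedral hemiaminal chelate, not isolated) | CC(C)=CCC/C(C)=C/CC/C(C)=C/CCC(CCl)(O[Li])N(C)OC | intermediate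
6 | (5E,9E)-1-chloro-6,10,14-trimethylpentadeca-5,9,13-trien-2-one | CC(C)=CCC/C(C)=C/CC/C(C)=C/CCC(=O)CCl | intermediate
7 | (6E,10E)-3-(chloromethyl)-7,11,15-trimethylhexadeca-1,6,10,14-tetraen-3-ol (racemic) | CC(C)=CCC/C(C)=C/CC/C(C)=C/CCC(O)(CCl)C=C | intermediate
8 | 2-ethenyl-2-[(3E,7E)-4,8,12-trimethyltrideca-3,7,11-trien-1-yl]oxirane (racemic) | CC(C)=CCC/C(C)=C/CC/C(C)=C/CCC1(C=C)CO1 | intermediate
9 | methyl 2-bromo-4-iodobenzoate | COC(=O)c1ccc(I)cc1Br | starting material
10 | [3-bromo-4-(methoxycarbonyl)phenyl](2,4,6-trimethylphenyl)iodonium trifluoromethanesulfonate | COC(=O)c1ccc([I+]c2c(C)cc(C)cc2C)cc1Br.[O-]S(=O)(=O)C(F)(F)F | intermediate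
11 | methyl 2-bromo-3,4-didehydrobenzoate (aryne, not isolated) | COC(=O)C1=C(Br)C#CC=C1 | intermediate
12 | 1-[2-bromo-3-(methoxycarbonyl)-6-aryl anion] oxiranium zwitterion from 8 and 11 (O-aryl oxiranium with the carbanion ortho to oxygen and to bromine, not isolated) | CC(C)=CCC/C(C)=C/CC/C(C)=C/CCC1(C=C)C[O+]1C2=[C-]C(Br)=C(C(=O)OC)C=C2 | intermediate
13 | methyl 6-bromo-3-[(3E,7E)-4,8,12-trimethyltrideca-3,7,11-trien-1-yl]-2,5-dihydro-1-benzoxepine-7-carboxylate | CC(C)=CCC/C(C)=C/CC/C(C)=C/CCC1=CCc2c(Br)c(C(=O)OC)ccc2OC1 | intermediate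
14 | 6-bromo-3-[(3E,7E)-4,8,12-trimethyltrideca-3,7,11-trien-1-yl]-2,5-dihydro-1-benzoxepine-7-carboxylic acid | CC(C)=CCC/C(C)=C/CC/C(C)=C/CCC1=CCc2c(Br)c(C(=O)O)ccc2OC1 | intermediate
15 | chloromagnesium carboxylate of 14 (not isolated) | CC(C)=CCC/C(C)=C/CC/C(C)=C/CCC1=CCc2c(Br)c(C(=O)O[Mg]Cl)ccc2OC1 | intermediate
16 | chloromagnesium 6-(chloromagnesio) carboxylate (ring-magnesiated at C6, not isolated) | CC(C)=CCC/C(C)=C/CC/C(C)=C/CCC1=CCc2c([Mg]Cl)c(C(=O)O[Mg]Cl)ccc2OC1 | intermediate
17 | callophycoic acid F, 3-[(3E,7E)-4,8,12-trimethyltrideca-3,7,11-trien-1-yl]-2,5-dihydro-1-benzoxepine-7-carboxylic acid | CC(C)=CCC/C(C)=C/CC/C(C)=C/CCC1=CCc2cc(C(=O)O)ccc2OC1 | target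

**Step count**
Total: 8 steps. Longest linear sequence: 7 steps (steps 1, 2, 3, 4, 6, 7, 8 from farnesyl bromide); step 5 is a one-step side branch.

**Steps most likely to fail**

1. Step 6 (proposed new method). The weakly nucleophilic oxirane oxygen may lose to ene reactions of the aryne at the three trisubstituted chain olefins, or the zwitterion may collapse by a 1,2-shift to a five-membered ring instead of the seven-membered one. The fallback uses known chemistry, sets out from chloroketone 6 and returns to the route at 17. Williamson etherification of 6 with commercial methyl 4-hydroxy-3-(prop-2-en-1-yl)benzoate (K2CO3, cat. NaI, acetone, 50 °C) should give the aryloxymethyl ketone methyl 4-{[(5E,9E)-6,10,14-trimethyl-2-oxopentadeca-5,9,13-trien-1-yl]oxy}-3-(prop-2-en-1-yl)benzoate F1. Wittig methylenation (Ph3P=CH2 from Ph3PCH3Br and KOtBu, THF, 0 °C) should give the diene methyl 4-{[(5E,9E)-6,10,14-trimethyl-2-methylidenepentadeca-5,9,13-trien-1-yl]oxy}-3-(prop-2-en-1-yl)benzoate F2. Ring-closing metathesis of the 1,1-disubstituted and the terminal olefin with second-generation Grubbs catalyst RuCl2(=CHPh)(PCy3)(H2IMes) (CH2Cl2, 40 °C) should close the oxepine at C3=C4 and give methyl 3-[(3E,7E)-4,8,12-trimethyltrideca-3,7,11-trien-1-yl]-2,5-dihydro-1-benzoxepine-7-carboxylate F3; the trisubstituted chain olefins are expected to stay out of the metathesis. Saponification (LiOH, THF/MeOH/H2O) would then give 17.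

2. Step 8. The bromine–magnesium exchange may be sluggish at the electron-rich, doubly ortho-substituted carboxylate, so that quenching returns unchanged 14. The fallback replaces the polar organometallic step by a radical chain reduction at the ester stage; it sets out from 13 and returns at 17. Hydrodebromination of 13 with Bu3SnH and AIBN (benzene, 80 °C, high hydride concentration to keep radical lifetimes short and limit olefin isomerisation) should give methyl 3-[(3E,7E)-4,8,12-trimethyltrideca-3,7,11-trien-1-yl]-2,5-dihydro-1-benzoxepine-7-carboxylate F4, which LiOH saponification would convert into 17.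

3. Step 3. The basic vinyl Grignard reagent may enolise the α-chloroketone or attack the C–Cl carbon instead of the carbonyl. The fallback avoids the chloroketone altogether; it sets out from Weinreb amide 4 and returns at 8. Addition of CH2=CHMgBr to 4 (THF, 0 °C, inverse quench into cold dilute acid to prevent conjugate addition of the liberated amine) should give the vinyl ketone (6E,10E)-7,11,15-trimethylhexadeca-1,6,10,14-tetraen-3-one F5. Corey–Chaykovsky epoxidation with dimethylsulfonium methylide (Me3SI, n-BuLi, THF, −10 °C), which adds 1,2 to enones, would then give oxirane 8.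

**Further compounds**
F1 | step 6 | methyl 4-{[(5E,9E)-6,10,14-trimethyl-2-oxopentadeca-5,9,13-trien-1-yl]oxy}-3-(prop-2-en-1-yl)benzoate | CC(C)=CCC/C(C)=C/CC/C(C)=C/CCC(=O)COc1ccc(C(=O)OC)cc1CC=C
F2 | step 6 | methyl 4-{[(5E,9E)-6,10,14-trimethyl-2-methylidenepentadeca-5,9,13-trien-1-yl]oxy}-3-(prop-2-en-1-yl)benzoate | CC(C)=CCC/C(C)=C/CC/C(C)=C/CCC(=C)COc1ccc(C(=O)OC)cc1CC=C
F3 | step 6 | methyl 3-[(3E,7E)-4,8,12-trimethyltrideca-3,7,11-trien-1-yl]-2,5-dihydro-1-benzoxepine-7-carboxylate | CC(C)=CCC/C(C)=C/CC/C(C)=C/CCC1=CCc2cc(C(=O)OC)ccc2OC1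
F4 | step 8 | methyl 3-[(3E,7E)-4,8,12-trimethyltrideca-3,7,11-trien-1-yl]-2,5-dihydro-1-benzoxepine-7-carboxylate | CC(C)=CCC/C(C)=C/CC/C(C)=C/CCC1=CCc2cc(C(=O)OC)ccc2OC1
F5 | step 3 | (6E,10E)-7,11,15-trimethylhexadeca-1,6,10,14-tetraen-3-one | CC(C)=CCC/C(C)=C/CC/C(C)=C/CCC(=O)C=C
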